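**Retrosynthetic overview**
1. The enal bond C14=C15′ is cut by a directed crossed aldol condensation: the 5α (trans-fused) C20 aldehyde is the donor, as its metalated aldimine, and the 5β (cis-fused) C20 aldehyde is the acceptor; both C19 acids travel as allyl esters.
2. In each half C11–C12 is cut: a C11 phenyl sulfone on the bicyclic core is alkylated with one iodo acetal (C12–C15, C13 from an oxazolidinone alkylation) and then desulfonylated.
3. Both cores come from one Diels–Alder adduct. The feature used is ring B, which carries C17 on C8 and the C11 carbon on C9 beside quaternary C10; this is what methyl but-2-ynoate leaves when it adds across C7 and C10 of a ring-A 2-vinylcyclohexene (bonds C7–C8 and C9–C10).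
4. The halves part at C5: Pd/C hydrogenation on the α-face gives the trans core, where C9–H is set by deconjugative protonation; hydroxyl-directed iridium hydrogenation on the β-face gives the cis core, where C11 is removed by decarboxylation and put back on the convex face by a formaldehyde ene reaction.
5. Ring order: ring A first (cyclohexanone β-keto ester, quaternary C4 by chiral-enamine methylation), then ring B by the cycloaddition.

Key step: step 8

Remark on numbering: labdane numbering is used for all bicyclic compounds, including the C14/C15 "drimane" cores (C17 on C8, C11 on C9, C18 α and C19 β on C4, C20 on C10).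
Remark on step 2 (assumption): the HMPA regime is taken as the one giving the (S)-keto ester; the same auxiliary gives the antipode when THF replaces HMPA, so either sense is accessible.

**Ring A and the diene**

Step 1
Reactants: 1 ethyl 2-oxocyclohexane-1-carboxylate; 2 tert-butyl D-valinate
Product: 3 ethyl 2-{[(2R)-1-tert-butoxy-3-methyl-1-oxobutan-2-yl]amino}cyclohex-1-ene-1-carboxylate
Conditions: BF3·OEt2 (cat.), benzene, reflux, Dean–Stark
Reagents that add atoms: none
Why: Condensation of the β-keto ester with the amino ester gives the hydrogen-bonded enamino ester (vinylogous carbamate) that carries the chiral auxiliary for the next step.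

Step 2
Reactants: 3 valine enamino ester
Product: 5 ethyl (S)-1-methyl-2-oxocyclohexane-1-carboxylate, via methylated imine 4 (not isolated)
Conditions: LiN(iPr)2, toluene, −78 °C; HMPA (1 equiv); MeI, −78 to −55 °C; then 1 M aq. HCl, rt
Reagents that add atoms: iodomethane CI; water O
Why: Asymmetric alkylation of a chiral lithio-enamine: the lithium aza-enolate is held in a chelate by the valine ester, whose isopropyl group leaves one face open to iodomethane, so the quaternary centre (future C4, S) is set before hydrolysis returns the ketone and the auxiliary.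

Step 3
Reactants: 5 ethyl (S)-1-methyl-2-oxocyclohexane-1-carboxylate
Product: 6 ethyl (1S)-1,3-dimethyl-2-oxocyclohexane-1-carboxylate (C3 epimers)
Conditions: LiN(iPr)2, THF, −78 °C; MeI, −78 to 0 °C
Reagents that add atoms: iodomethane CI
Why: Enolate alkylation at the only enolisable α-carbon (future C10) brings in C20; the new centre is a mixture and becomes sp2 in step 4.

Step 4
Reactants: 6 ethyl (1S)-1,3-dimethyl-2-oxocyclohexane-1-carboxylate
Product: 7 ethyl (S)-1,3-dimethyl-2-{[(trifluoromethyl)sulfonyl]oxy}cyclohex-2-ene-1-carboxylate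
Conditions: KN(SiMe3)2, THF, −78 °C; PhNTf2, −78 to 0 °C
Reagents that add atoms: N-phenylbis(trifluoromethanesulfonimide) O=S(=O)(N(c1ccccc1)S(=O)(=O)C(F)(F)F)C(F)(F)F
Why: Enol triflate formation: the single α-hydrogen is removed and the potassium enolate is O-sulfonylated, giving the tetrasubstituted C5=C10 alkene with C4 untouched.

Step 5
Reactants: 7 enol triflate
Product: 8 ethyl (S)-1,3-dimethyl-2-vinylcyclohex-2-ene-1-carboxylate
Conditions: CH2=CHSnBu3, Pd(PPh3)4 (5 mol %), LiCl, THF, reflux
Reagents that add atoms: tributyl(vinyl)stannane C=C[Sn](CCCC)(CCCC)CCCC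
Why: Stille cross-coupling (oxidative addition of zerovalent palladium into the enol triflate, chloride-assisted transmetalation, reductive elimination) attaches C6–C7 and completes the diene.

Step 6
Reactants: 8 diene ester
Product: 9 [(S)-1,3-dimethyl-2-vinylcyclohex-2-en-1-yl]methanol
Conditions: LiAlH4, Et2O, 0 °C
Reagents that add atoms: none
Why: Hydride reduction of the ester gives the neopentyl alcohol C19–OH; the unactivated diene does not react with LiAlH4.

Step 7
Reactants: 9 dienol
Product: 10 (S)-tert-butyl[(1,3-dimethyl-2-vinylcyclohex-2-en-1-yl)methoxy]diphenylsilane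
Conditions: t-BuPh2SiCl, imidazole, DMAP (cat.), DMF, rt to 40 °C
Reagents that add atoms: tert-butyl(chloro)diphenylsilane CC(C)(C)[Si](Cl)(c1ccccc1)c1ccccc1
Why: Silylation of the hindered primary alcohol gives the robust, bulky silyl ether that is to shield one face of the diene.

**Key cycloaddition and common intermediate**

Step 8
Reactants: 10 silyl ether diene; 11 methyl but-2-ynoate
Product: 12 methyl 19-(tert-butyldiphenylsilyloxy)drima-5,8-dien-11-oate (C19 and C20 cis, both β)
Conditions: 11 (5 equiv), BHT (cat.), CH2Cl2, 13 kbar, 55 °C, 72 h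
Reagents that add atoms: none
Why: Diels–Alder [4+2] cycloaddition of the semicyclic diene C10=C5–C6=C7 with the alkynoate, concerted but asynchronous: the open terminus C7 bonds first to the β-carbon of the butynoate (C8, bearing C17) and the ester-bearing carbon C9 then closes onto fully substituted C10, the "ortho" orientation expected from the larger HOMO coefficient at C7 and the larger LUMO coefficient at the β-carbon. The closest known reaction type is the cycloaddition of 1,3,3-trimethyl-2-vinylcyclohexene with acetylenic esters, the classical entry to drimanes; because the β-methyl alkynoate is a weaker dienophile and the diene terminus carries a (Z)-methyl, high pressure (large negative activation volume) is used instead of heat, which also avoids a 1,5-hydrogen shift of the diene. Ring B is closed by the cycloaddition itself as a six-membered cyclohexa-1,4-diene, both σ-bonds (C7–C8 and C9–C10) being formed suprafacially in one step. The only new stereocentre is quaternary C10: ring A is a half-chair in which the silyloxymethyl group on C4 should take the pseudoaxial site to avoid allylic strain with the coplanar vinyl group and, with its silyl ether arm, cover that face of C5–C6, so the dienophile enters anti to C19 and C20 is pushed to the C19 face. The step needs regioselectivity (C11 on C9, C17 on C8), secured by the polarisation of the diene, and facial selectivity, secured by the C4 substituent; an alkyne dienophile raises no endo/exo question, and any C10 epimer is removed by chromatography here.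

Step 9
Reactants: 12 silyl ether adduct
Product: 13 methyl 19-hydroxydrima-5,8-dien-11-oate
Conditions: Bu4NF, AcOH (1:1), THF, 45 °C
Reagents that add atoms: none
Why: Fluoride-mediated desilylation, buffered so that the skipped dienoate is not deprotonated at C7, frees the C19 alcohol for both branches.

**Side-chain iodide (C12–C15)**

Step 10
Reactants: 14 (S)-4-benzyl-3-propanoyloxazolidin-2-one
Product: 15 (S)-4-benzyl-3-[(R)-2-methylpent-4-enoyl]oxazolidin-2-one
Conditions: NaN(SiMe3)2, THF, −78 °C; allyl iodide, −78 to −45 °C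
Reagents that add atoms: allyl iodide C=CCI
Why: Evans alkylation: the chelated (Z)-sodium enolate is allylated on the face away from the benzyl group, which sets the stereocentre that becomes C13 (R here).

Step 11
Reactants: 15 alkylated imide
Product: 16 (R)-2-methylpent-4-en-1-ol
Conditions: LiBH4, MeOH (1 equiv), Et2O, 0 °C
Reagents that add atoms: none
Why: Reductive cleavage of the N-acyl oxazolidinone gives the primary alcohol and returns the auxiliary without epimerisation.

Step 12
Reactants: 16 (R)-2-methylpent-4-en-1-ol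
Product: 17 (R)-5-iodo-4-methylpent-1-ene
Conditions: I2, PPh3, imidazole, CH2Cl2, 0 °C to rt
Reagents that add atoms: iodine II
Why: Appel-type iodination of the primary alcohol (SN2 on the alkoxyphosphonium ion at the future C12; the stereocentre is not involved).

Step 13
Reactants: 17 (R)-5-iodo-4-methylpent-1-ene
Product: 19 (R)-4-iodo-1,1-dimethoxy-3-methylbutane, via (R)-4-iodo-3-methylbutanal 18 (not isolated)
Conditions: O3, CH2Cl2/MeOH, −78 °C; Me2S, to rt; then HC(OMe)3, TsOH·H2O (cat.), rt
Reagents that add atoms: trimethyl orthoformate COC(OC)OC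
Why: Ozonolysis of the terminal alkene removes one carbon and gives aldehyde C15, which is masked in the same flask as the dimethyl acetal so that the iodide can later meet a carbanion.

**Trans-fused (5α) half**

Step 14
Reactants: 13 methyl 19-hydroxydrima-5,8-dien-11-oate
Product: 20 methyl 19-hydroxy-5α-drim-8-en-11-oate
Conditions: H2 (3 atm), 10% Pd/C, EtOH, rt
Reagents that add atoms: none
Why: Heterogeneous catalytic hydrogenation of the trisubstituted C5=C6 bond from the α-face, opposite the C20 methyl and the C19 group, sets C5 (H α, trans-decalin) as in the classical drimane diester series; the tetrasubstituted enoate is left.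

Step 15
Reactants: 20 trans hydroxy ester
Product: 21 11-methoxy-11-oxo-5α-drim-8-en-19-oic acid
Conditions: CrO3, H2SO4, H2O, acetone, 0 °C to rt
Reagents that add atoms: water O
Why: Jones oxidation of the primary alcohol through the aldehyde hydrate gives the C19 acid; the conjugated ester and the hindered alkene are inert.

Step 16
Reactants: 21 trans acid ester
Product: 23 11-methoxy-11-oxo-5α-drim-8(17)-en-19-oic acid (9α-H), via dilithium dienolate 22 (not isolated)
Conditions: LiN(iPr)2 (2.4 equiv), THF, −78 to −10 °C; then AcOH, THF, −78 °C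
Reagents that add atoms: none
Why: Deconjugative kinetic protonation of an ester dienolate (β-cyclogeranate type): once the carboxylate has formed, the base removes a C17 hydrogen syn to the ester, and the exocyclic dienolate is protonated at its α-carbon C9 from the α-face, anti to the axial C20 methyl of the trans-decalin, which sets C9 (H α, C11 β) and the 8(17)-alkene.

Step 17
Reactants: 23 deconjugated acid ester
Product: 24 11-hydroxy-5α-drim-8(17)-en-19-oic acid
Conditions: LiBHEt3 (4 equiv), THF, 0 °C to rt; aq. NH4Cl
Reagents that add atoms: none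
Why: Chemoselective hydride reduction: the methyl ester goes to the C11 alcohol while the lithium carboxylate at C19 is not reduced by the borohydride.

Step 18
Reactants: 24 trans hydroxy acid
Product: 25 allyl 11-hydroxy-5α-drim-8(17)-en-19-oate
Conditions: allyl bromide, K2CO3, DMF, rt
Reagents that add atoms: allyl bromide C=CCBr
Why: Carboxylate O-alkylation (SN2) protects the hindered acid as an ester that can be removed at the end under neutral conditions; the alcohol is not alkylated by carbonate.

Step 19
Reactants: 25 trans allyl ester alcohol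
Product: 26 allyl 11-(phenylsulfanyl)-5α-drim-8(17)-en-19-oate
Conditions: PhSSPh, Bu3P, pyridine, 60 °C
Reagents that add atoms: diphenyl disulfide c1ccc(SSc2ccccc2)cc1
Why: Mukaiyama–Hata thioetherification: the alkoxyphosphonium ion at primary C11 is displaced by thiophenolate (SN2), and C9 is not involved.

Step 20
Reactants: 26 trans sulfide
Product: 27 allyl 11-(phenylsulfonyl)-5α-drim-8(17)-en-19-oate
Conditions: (NH4)6Mo7O24·4H2O (10 mol %), 30% H2O2, EtOH, 0 °C to rt
Reagents that add atoms: hydrogen peroxide OO
Why: Molybdate-catalysed peroxide oxidation takes the sulfide to the sulfone and leaves the unactivated 1,1-disubstituted alkene and the allyl ester untouched.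

Step 21
Reactants: 27 trans sulfone; 19 (R)-4-iodo-1,1-dimethoxy-3-methylbutane
Product: 28 allyl 15,15-dimethoxy-11-(phenylsulfonyl)-5α-labd-8(17)-en-19-oate (C11 epimers; C13 as in 19)
Conditions: LiN(iPr)2, THF/HMPA, −78 °C; 19, −78 to −20 °C
Reagents that add atoms: none
Why: Alkylation of the α-sulfonyl carbanion at C11 with the primary iodide (SN2) forms C11–C12; the C11 epimers converge in step 22 and C13 is that of 19.

Step 22
Reactants: 28 trans alkylated sulfone
Product: 29 allyl (13S)-15,15-dimethoxy-5α-labd-8(17)-en-19-oate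
Conditions: 6% Na(Hg), Na2HPO4, MeOH/THF, −20 °C
Reagents that add atoms: none
Why: Reductive desulfonylation by electron transfer from sodium amalgam replaces the sulfonyl group at C11 by hydrogen; isolated alkenes, the acetal and the hindered ester are not reduced.

Step 23
Reactants: 29 trans acetal
Product: 30 allyl (13S)-15-oxo-5α-labd-8(17)-en-19-oate
Conditions: PPTS (cat.), acetone/H2O, 50 °C
Reagents that add atoms: water O
Why: Mild acid-catalysed acetal hydrolysis frees the C15 aldehyde without isomerising the exocyclic alkene.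

Step 24
Reactants: 30 trans aldehyde
Product: 31 N-cyclohexyl aldimine of 30
Conditions: cyclohexylamine, 4 Å MS, Et2O, 0 °C to rt
Reagents that add atoms: cyclohexylamine NC1CCCCC1
Why: Imine condensation turns this aldehyde into the partner that will be metalated, which assigns it the donor role in the crossed aldol (Wittig directed aldol).

**Cis-fused (5β) half**

Step 25
Reactants: 13 methyl 19-hydroxydrima-5,8-dien-11-oate
Product: 32 methyl 19-hydroxy-5β-drim-8-en-11-oate
Conditions: [Ir(cod)(PCy3)(py)]PF6 (5 mol %), H2 (1 atm), CH2Cl2, 0 °C to rt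
Reagents that add atoms: none
Why: Hydroxyl-directed homogeneous hydrogenation: the homoallylic C19–OH binds the cationic iridium hydride and hydrogen is delivered to the β-face of C5=C6, against the steric bias, which sets C5 (H β, cis-decalin); the remote tetrasubstituted enoate is not directed and should remain.

Step 26
Reactants: 32 cis hydroxy ester
Product: 33 11-methoxy-11-oxo-5β-drim-8-en-19-oic acid
Conditions: CrO3, H2SO4, H2O, acetone, 0 °C to rt
Reagents that add atoms: water O
Why: Jones oxidation of the primary alcohol through the aldehyde hydrate gives the C19 acid, as in step 15.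

Step 27
Reactants: 33 cis acid ester
Product: 34 5β-drim-8-ene-11,19-dioic acid
Conditions: n-PrSLi (3 equiv), HMPA, rt; then 1 M HCl
Reagents that add atoms: none
Why: SN2 dealkylation: the thiolate attacks the methyl carbon of the hindered conjugated ester, which avoids acyl substitution at the shielded carbonyl.

Step 28
Reactants: 34 cis diacid
Product: 36 11-nor-5β-drim-8-en-19-oic acid (C8=C9, C17 methyl on C8), via deconjugated diacid 35 (not isolated)
Conditions: quinoline, 210 °C, sealed tube
Reagents that add atoms: none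
Why: Thermal decarboxylation of an α,β-unsaturated acid: amine-mediated isomerisation to the β,γ-unsaturated acid 35, then a retro-ene loss of CO2 that returns the double bond to C8=C9; the saturated tertiary C19 acid has no such pathway.

Step 29
Reactants: 36 11-nor acid
Product: 37 allyl 11-nor-5β-drim-8-en-19-oate
Conditions: allyl bromide, K2CO3, DMF, rt
Reagents that add atoms: allyl bromide C=CCBr
Why: Carboxylate O-alkylation (SN2) gives the allyl ester, as in step 18.

Step 30
Reactants: 37 11-nor allyl ester
Product: 38 allyl 11-hydroxy-5β-drim-8(17)-en-19-oate (9α-H)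
Conditions: Me2AlCl (2.5 equiv), (CH2O)n, CH2Cl2, −78 to 0 °C
Reagents that add atoms: formaldehyde C=O
Why: Lewis acid-promoted carbonyl-ene reaction: formaldehyde bonds to the less substituted alkene carbon C9 from the convex β-face of the cis-decalin (anti to the axial C1 on C10) and takes a hydrogen from the C17 methyl, which is syn to the vinylic hydrogen, so C11 ends β (H9 α) with the 8(17)-alkene; carbon is the group delivered to the open face here, whereas protonation of a dienolate in this cis series would put hydrogen there and give the C9 epimer.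

Step 31
Reactants: 38 cis allyl ester alcohol
Product: 39 allyl 11-(phenylsulfanyl)-5β-drim-8(17)-en-19-oate
Conditions: PhSSPh, Bu3P, pyridine, 60 °C
Reagents that add atoms: diphenyl disulfide c1ccc(SSc2ccccc2)cc1
Why: Mukaiyama–Hata thioetherification by SN2 at primary C11, as in step 19.

Step 32
Reactants: 39 cis sulfide
Product: 40 allyl 11-(phenylsulfonyl)-5β-drim-8(17)-en-19-oate
Conditions: (NH4)6Mo7O24·4H2O (10 mol %), 30% H2O2, EtOH, 0 °C to rt
Reagents that add atoms: hydrogen peroxide OO
Why: Molybdate-catalysed sulfide-to-sulfone oxidation that spares the alkenes, as in step 20.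

Step 33
Reactants: 40 cis sulfone; 19 (R)-4-iodo-1,1-dimethoxy-3-methylbutane
Product: 41 allyl 15,15-dimethoxy-11-(phenylsulfonyl)-5β-labd-8(17)-en-19-oate (C11 epimers; C13 as in 19)
Conditions: LiN(iPr)2, THF/HMPA, −78 °C; 19, −78 to −20 °C
Reagents that add atoms: none
Why: Alkylation of the α-sulfonyl carbanion at C11 with the primary iodide (SN2) forms C11–C12, as in step 21.

Step 34
Reactants: 41 cis alkylated sulfone
Product: 42 allyl (13S)-15,15-dimethoxy-5β-labd-8(17)-en-19-oate
Conditions: 6% Na(Hg), Na2HPO4, MeOH/THF, −20 °C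
Reagents that add atoms: none
Why: Reductive desulfonylation with sodium amalgam, as in step 22.

Step 35
Reactants: 42 cis acetal
Product: 43 allyl (13S)-15-oxo-5β-labd-8(17)-en-19-oate
Conditions: PPTS (cat.), acetone/H2O, 50 °C
Reagents that add atoms: water O
Why: Mild acid-catalysed acetal hydrolysis frees the C15′ aldehyde, the acceptor for the aldol.

**Union**

Step 36
Reactants: 31 trans aldimine; 43 cis aldehyde
Product: 46 bis(allyl ester) of the target, via lithiated aldimine 44 (not isolated), via aldol imine 45 (not isolated)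
Conditions: LiN(iPr)2, THF, −78 to 0 °C; 43, −78 to −20 °C; then aq. oxalic acid, THF, rt to 45 °C
Reagents that add atoms: water O
Why: Directed aldol condensation (Wittig): the lithiated aldimine adds through C14 to the aldehyde carbon C15′ of 43, and acid hydrolysis of the imine with loss of water gives the 2-alkyl enal as the more stable (E) isomer (CHO trans to the C14′ chain); C13 and C13′ are not acidic in substrate or product.

Step 37
Reactants: 46 bis(allyl ester)
Product: 47 CNP0229303.1 (target diacid)
Conditions: Pd(PPh3)4 (5 mol %), sodium 4-toluenesulfinate, THF/MeOH, rt; then dilute HCl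
Reagents that add atoms: none
Why: Palladium-catalysed allyl transfer (a π-allyl complex of divalent palladium, formed from zerovalent palladium, is captured by sulfinate) frees both hindered acids under neutral conditions that the enal and the exocyclic alkenes tolerate.

**Compound list**

1 | ethyl 2-oxocyclohexane-1-carboxylate | CCOC(=O)C1CCCCC1=O | starting material
2 | tert-butyl D-valinate | CC(C)[C@@H](N)C(=O)OC(C)(C)C | starting material
3 | ethyl 2-{[(2R)-1-tert-butoxy-3-methyl-1-oxobutan-2-yl]amino}cyclohex-1-ene-1-carboxylate | CCOC(=O)C1=C(N[C@H](C(C)C)C(=O)OC(C)(C)C)CCCC1 | intermediate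
4 | ethyl (1S)-2-{[(2R)-1-tert-butoxy-3-methyl-1-oxobutan-2-yl]imino}-1-methylcyclohexane-1-carboxylate | CCOC(=O)[C@@]1(C)CCCCC1=N[C@H](C(C)C)C(=O)OC(C)(C)C | intermediate
5 | ethyl (S)-1-methyl-2-oxocyclohexane-1-carboxylate | CCOC(=O)[C@@]1(C)CCCCC1=O | intermediate
6 | ethyl (1S)-1,3-dimethyl-2-oxocyclohexane-1-carboxylate (C3 epimers) | CCOC(=O)[C@@]1(C)CCCC(C)C1=O | intermediate
7 | ethyl (S)-1,3-dimethyl-2-{[(trifluoromethyl)sulfonyl]oxy}cyclohex-2-ene-1-carboxylate | CCOC(=O)[C@@]1(C)CCCC(C)=C1OS(=O)(=O)C(F)(F)F | intermediate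
8 | ethyl (S)-1,3-dimethyl-2-vinylcyclohex-2-ene-1-carboxylate | CCOC(=O)[C@@]1(C)CCCC(C)=C1C=C | intermediate
9 | [(S)-1,3-dimethyl-2-vinylcyclohex-2-en-1-yl]methanol | C=CC1=C(C)CCC[C@]1(C)CO | intermediate
10 | (S)-tert-butyl[(1,3-dimethyl-2-vinylcyclohex-2-en-1-yl)methoxy]diphenylsilane | C=CC1=C(C)CCC[C@]1(C)CO[Si](c1ccccc1)(c1ccccc1)C(C)(C)C | intermediate
11 | methyl but-2-ynoate | CC#CC(=O)OC | starting material
12 | methyl 19-(tert-butyldiphenylsilyloxy)drima-5,8-dien-11-oate (C19, C20 β) | CC1=C(C(=O)OC)[C@@]2(C)CCC[C@](C)(CO[Si](c3ccccc3)(c3ccccc3)C(C)(C)C)C2=CC1 | intermediate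
13 | methyl 19-hydroxydrima-5,8-dien-11-oate | CC1=C(C(=O)OC)[C@@]2(C)CCC[C@](C)(CO)C2=CC1 | intermediate
14 | (S)-4-benzyl-3-propanoyloxazolidin-2-one | CCC(=O)N1[C@@H](Cc2ccccc2)COC1=O | starting material
15 | (S)-4-benzyl-3-[(R)-2-methylpent-4-enoyl]oxazolidin-2-one | C=CC[C@@H](C)C(=O)N1[C@@H](Cc2ccccc2)COC1=O | intermediate
16 | (R)-2-methylpent-4-en-1-ol | C=CC[C@@H](C)CO | intermediate
17 | (R)-5-iodo-4-methylpent-1-ene | C=CC[C@@H](C)CI | intermediate
18 | (R)-4-iodo-3-methylbutanal | O=CC[C@@H](C)CI | intermediate
19 | (R)-4-iodo-1,1-dimethoxy-3-methylbutane | COC(OC)C[C@@H](C)CI | intermediate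
20 | methyl 19-hydroxy-5α-drim-8-en-11-oate (trans-fused) | CC1=C(C(=O)OC)[C@@]2(C)CCC[C@](C)(CO)[C@@H]2CC1 | intermediate
21 | 11-methoxy-11-oxo-5α-drim-8-en-19-oic acid | CC1=C(C(=O)OC)[C@@]2(C)CCC[C@](C)(C(=O)O)[C@@H]2CC1 | intermediate
22 | dilithium 8(17),9(11)-dienolate of 21 | C=C1CC[C@@H]2[C@](C)(CCC[C@]2(C)C(=O)O[Li])C1=C(OC)O[Li] | intermediate
23 | 11-methoxy-11-oxo-5α-drim-8(17)-en-19-oic acid (9α-H) | C=C1CC[C@@H]2[C@](C)(CCC[C@]2(C)C(=O)O)[C@H]1C(=O)OC | intermediate
24 | 11-hydroxy-5α-drim-8(17)-en-19-oic acid | C=C1CC[C@@H]2[C@](C)(CCC[C@]2(C)C(=O)O)[C@H]1CO | intermediate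
25 | allyl 11-hydroxy-5α-drim-8(17)-en-19-oate | C=C1CC[C@@H]2[C@](C)(CCC[C@]2(C)C(=O)OCC=C)[C@H]1CO | intermediate
26 | allyl 11-(phenylsulfanyl)-5α-drim-8(17)-en-19-oate | C=C1CC[C@@H]2[C@](C)(CCC[C@]2(C)C(=O)OCC=C)[C@H]1CSc1ccccc1 | intermediate
27 | allyl 11-(phenylsulfonyl)-5α-drim-8(17)-en-19-oate | C=C1CC[C@@H]2[C@](C)(CCC[C@]2(C)C(=O)OCC=C)[C@H]1CS(=O)(=O)c1ccccc1 | intermediate
28 | allyl 15,15-dimethoxy-11-(phenylsulfonyl)-5α-labd-8(17)-en-19-oate (C11 epimers; C13 as in 29, 13R by CIP because of the sulfone) | C=C1CC[C@@H]2[C@](C)(CCC[C@]2(C)C(=O)OCC=C)[C@H]1C(C[C@H](C)CC(OC)OC)S(=O)(=O)c1ccccc1 | intermediate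
29 | allyl (13S)-15,15-dimethoxy-5α-labd-8(17)-en-19-oate | C=C1CC[C@@H]2[C@](C)(CCC[C@]2(C)C(=O)OCC=C)[C@H]1CC[C@H](C)CC(OC)OC | intermediate
30 | allyl (13S)-15-oxo-5α-labd-8(17)-en-19-oate | C=C1CC[C@@H]2[C@](C)(CCC[C@]2(C)C(=O)OCC=C)[C@H]1CC[C@H](C)CC=O | intermediate
31 | allyl (13S)-15-(cyclohexylimino)-5α-labd-8(17)-en-19-oate | C=C1CC[C@@H]2[C@](C)(CCC[C@]2(C)C(=O)OCC=C)[C@H]1CC[C@H](C)C/C=N/C3CCCCC3 | intermediate
32 | methyl 19-hydroxy-5β-drim-8-en-11-oate (cis-fused) | CC1=C(C(=O)OC)[C@@]2(C)CCC[C@](C)(CO)[C@H]2CC1 | intermediate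
33 | 11-methoxy-11-oxo-5β-drim-8-en-19-oic acid | CC1=C(C(=O)OC)[C@@]2(C)CCC[C@](C)(C(=O)O)[C@H]2CC1 | intermediate
34 | 5β-drim-8-ene-11,19-dioic acid | CC1=C(C(=O)O)[C@@]2(C)CCC[C@](C)(C(=O)O)[C@H]2CC1 | intermediate
35 | 5β-drim-8(17)-ene-11,19-dioic acid (C9 epimers) | C=C1CC[C@H]2[C@](C)(CCC[C@]2(C)C(=O)O)C1C(=O)O | intermediate
36 | 11-nor-5β-drim-8-en-19-oic acid | CC1=C[C@@]2(C)CCC[C@](C)(C(=O)O)[C@H]2CC1 | intermediate
37 | allyl 11-nor-5β-drim-8-en-19-oate | CC1=C[C@@]2(C)CCC[C@](C)(C(=O)OCC=C)[C@H]2CC1 | intermediate
38 | allyl 11-hydroxy-5β-drim-8(17)-en-19-oate (9α-H) | C=C1CC[C@H]2[C@](C)(CCC[C@]2(C)C(=O)OCC=C)[C@H]1CO | intermediate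
39 | allyl 11-(phenylsulfanyl)-5β-drim-8(17)-en-19-oate | C=C1CC[C@H]2[C@](C)(CCC[C@]2(C)C(=O)OCC=C)[C@H]1CSc1ccccc1 | intermediate
40 | allyl 11-(phenylsulfonyl)-5β-drim-8(17)-en-19-oate | C=C1CC[C@H]2[C@](C)(CCC[C@]2(C)C(=O)OCC=C)[C@H]1CS(=O)(=O)c1ccccc1 | intermediate
41 | allyl 15,15-dimethoxy-11-(phenylsulfonyl)-5β-labd-8(17)-en-19-oate (C11 epimers; C13 as in 42) | C=C1CC[C@H]2[C@](C)(CCC[C@]2(C)C(=O)OCC=C)[C@H]1C(C[C@H](C)CC(OC)OC)S(=O)(=O)c1ccccc1 | intermediate
42 | allyl (13S)-15,15-dimethoxy-5β-labd-8(17)-en-19-oate | C=C1CC[C@H]2[C@](C)(CCC[C@]2(C)C(=O)OCC=C)[C@H]1CC[C@H](C)CC(OC)OC | intermediate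
43 | allyl (13S)-15-oxo-5β-labd-8(17)-en-19-oate | C=C1CC[C@H]2[C@](C)(CCC[C@]2(C)C(=O)OCC=C)[C@H]1CC[C@H](C)CC=O | intermediate
44 | N-lithio enamide (aza-enolate) of 31 | C=C1CC[C@@H]2[C@](C)(CCC[C@]2(C)C(=O)OCC=C)[C@H]1CC[C@H](C)C=CN([Li])C3CCCCC3 | intermediate
45 | aldol adduct, β-hydroxy aldimine (C14 and C15′ unassigned) | C=C1CC[C@@H]2[C@](C)(CCC[C@]2(C)C(=O)OCC=C)[C@H]1CC[C@H](C)C(C=NC3CCCCC3)C(O)C[C@@H](C)CC[C@H]1C(=C)CC[C@H]2[C@]1(C)CCC[C@]2(C)C(=O)OCC=C | intermediate
46 | bis(allyl ester) of the target, (E)-enal | C=C1CC[C@@H]2[C@](C)(CCC[C@]2(C)C(=O)OCC=C)[C@H]1CC[C@H](C)/C(C=O)=C\C[C@@H](C)CC[C@H]1C(=C)CC[C@H]2[C@]1(C)CCC[C@]2(C)C(=O)OCC=C | intermediate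
47 | CNP0229303.1 | C=C1CC[C@@H]2[C@](C)(CCC[C@]2(C)C(=O)O)[C@H]1CC[C@H](C)/C(C=O)=C\C[C@@H](C)CC[C@H]1C(=C)CC[C@H]2[C@]1(C)CCC[C@]2(C)C(=O)O | target

**Step count and risks**

Total step count: 37. Longest linear sequence: 22 steps (steps 1–9, then 14–24 or 25–35, then 36–37).

Steps most likely to fail:

1. Step 8 (key cycloaddition). The cycloaddition may be too slow for a β-substituted alkynoate on a hindered diene with a (Z)-methyl terminus, the diene may isomerise, and the two C4 substituents may discriminate the diene faces only weakly, so that the C10 epimer forms. The fallback sets out from 10 and returns at 12. The dienophile is changed to the far more electrophilic but-2-ynal, activated by Me2AlCl in CH2Cl2 at −78 °C (Lewis acid-catalysed Diels–Alder, lower temperature, tighter transition state). This should give 19-(tert-butyldiphenylsilyloxy)drima-5,8-dien-11-al F1. Pinnick oxidation (NaClO2, NaH2PO4, 2-methylbut-2-ene) would give 19-(tert-butyldiphenylsilyloxy)drima-5,8-dien-11-oic acid F2, and methylation (MeI, K2CO3, DMF) returns to 12.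

2. Step 30 (ene reaction). Bond formation at the neopentyl-type C9 may be slow, the developing tertiary cation at C8 may be captured by chloride, hydrogen may be lost from C7 instead of C17, or the allyl ester may interfere with the Lewis acid. The fallback sets out from 36 and returns at 38, making C9–C11 by allylboration. The C17 methyl of acid 36 is metalated with n-BuLi/KOt-Bu (carboxylate first, then the allyl anion) and trapped with 2-isopropoxy-4,4,5,5-tetramethyl-1,3,2-dioxaborolane to give 17-(pinacolboryl)-11-nor-5β-drim-8-en-19-oic acid F4. Reaction with formaldehyde through the six-membered chair transition state transfers the allyl unit with transposition, so that C11 bonds to C9 from the convex face and the 8(17)-alkene forms. Hydrolytic work-up gives 11-hydroxy-5β-drim-8(17)-en-19-oic acid F5, and allyl bromide/K2CO3 returns to 38.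

3. Step 25 (directed hydrogenation). Undirected addition from the open α-face may compete (poor facial selectivity), the enoate may be over-reduced, or the skipped diene may isomerise on the metal. The fallback sets out from 13 and returns at 33; it inverts the order of oxidation and hydrogenation so that a stronger, anionic director is in place. Jones oxidation of 13 gives 11-methoxy-11-oxodrima-5,8-dien-19-oic acid F3. Hydrogenation of its triethylammonium carboxylate with [Rh(nbd)(dppb)]BF4 under H2 (a cationic complex of univalent rhodium, carboxylate-directed) should deliver hydrogen from the C19 face and give 33 directly.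

Further compounds
F1 | step 8 | 19-(tert-butyldiphenylsilyloxy)drima-5,8-dien-11-al | CC1=C(C=O)[C@@]2(C)CCC[C@](C)(CO[Si](c3ccccc3)(c3ccccc3)C(C)(C)C)C2=CC1
F2 | step 8 | 19-(tert-butyldiphenylsilyloxy)drima-5,8-dien-11-oic acid | CC1=C(C(=O)O)[C@@]2(C)CCC[C@](C)(CO[Si](c3ccccc3)(c3ccccc3)C(C)(C)C)C2=CC1
F3 | step 25 | 11-methoxy-11-oxodrima-5,8-dien-19-oic acid | CC1=C(C(=O)OC)[C@@]2(C)CCC[C@](C)(C(=O)O)C2=CC1
F4 | step 30 | 17-(4,4,5,5-tetramethyl-1,3,2-dioxaborolan-2-yl)-11-nor-5β-drim-8-en-19-oic acid | CC1(C)OB(CC2=C[C@@]3(C)CCC[C@](C)(C(=O)O)[C@H]3CC2)OC1(C)C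
F5 | step 30 | 11-hydroxy-5β-drim-8(17)-en-19-oic acid | C=C1CC[C@H]2[C@](C)(CCC[C@]2(C)C(=O)O)[C@H]1CO
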